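**Retrosynthetic overview**

1. Ring numbering used here: C-1 carries the other ring, C-2 the phenethyl group, C-3 and C-6 are the carbonyl carbons, C-4 carries OH and C-5 the methyl group. The C-1–C-1' bond is cut last and is made by coupling the monomeric hydroxyquinone with its own reduced form, as in the presumed biosynthetic dimerisation.
2. The monomer comes from 3-ethoxy-2-methyl-5-(2-phenylethyl)phenol: ortho-oxygenation installs the C-3 oxygen, and hydrolysis of the ethoxy group releases the C-6 carbonyl.
3. Key disconnection: a benzannulation of 3-(2-phenylethyl)cyclobutenone (supplies C-4, C-1, C-2, C-3) with 1-ethoxyprop-1-yne (supplies C-5, C-6). A ketene–alkyne [2+2] forms C-5–C-4 and C-6–C-1, and a 6π electrocyclisation then forms C-4–C-3 after the old C-4–C-1 bond has opened.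
4. Enabling feature: in each quinone ring the oxygens on C-4 and C-6 flank the methyl-bearing C-5 in a 1,3 (resorcinol-type) relation, with the phenethyl-bearing C-2 para to C-5. This is the pattern a vinylketene oxygen plus an ynol-ether oxygen deliver, and it leaves C-3 and C-1 as the two CH positions for the third oxygen and the inter-ring bond.
5. Ring order: cyclobutenone ring (alkyne plus dichloroketene), then the six-membered carbocycle (key step), then quinone oxidation level, then dimer.

Key step: step 3

Remark: the target is drawn without a stereodescriptor, so the axis between the two quinone rings is treated as configurationally unspecified; the molecule has no stereocentre.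
Remark: 1-ethoxyprop-1-yne (ethyl 1-propynyl ether) is taken as a purchasable reagent.

**Route**

Step 1
Reactants: 1 4-phenylbut-1-yne; 2 trichloroacetyl chloride
Product: 3 4,4-dichloro-3-(2-phenylethyl)cyclobut-2-en-1-one
Conditions: Zn–Cu couple, Et2O/DME, rt, slow addition of 2
Reagents that add atoms: none
Why: Dichloroketene, made in the flask by zinc dechlorination of 2, should add to the terminal alkyne in a regioselective ketene–alkyne [2+2] cycloaddition in which the ketene carbonyl carbon bonds to the terminal alkyne carbon, so that the phenethyl group ends at C-3 of the cyclobutenone; no stereocentre is formed.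

Step 2
Reactants: 3 4,4-dichloro-3-(2-phenylethyl)cyclobut-2-en-1-one
Product: 4 3-(2-phenylethyl)cyclobut-2-en-1-one
Conditions: Zn dust, AcOH, TMEDA, EtOH, 0 °C to rt
Reagents that add atoms: none
Why: Zinc in buffered acetic acid should remove both chlorines alpha to the carbonyl by reductive dehalogenation through zinc enolates while leaving the strained enone intact; no stereocentre is formed.

Step 3
Reactants: 4 3-(2-phenylethyl)cyclobut-2-en-1-one; 5 1-ethoxyprop-1-yne
Product: 10 3-ethoxy-2-methyl-5-(2-phenylethyl)phenol, via vinylketene 6 (not isolated), via vinylcyclobutenone 7 (not isolated), via dienylketene 8 (not isolated), via cyclohexadienone 9 (not isolated)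
Conditions: toluene, 80 °C, sealed tube, Ar, 1.5 equiv 5
Reagents that add atoms: none
Why: Heating should open cyclobutenone 4 by 4π electrocyclic ring opening to vinylketene 6, whose electrophilic carbonyl carbon is attacked by the nucleophilic methyl-bearing carbon of ynol ether 5 in a regiospecific ketene–alkyne [2+2] cycloaddition that forms the C(methyl)–C(oxygen) bond and the C(ethoxy)–C(H) bond and gives 4-vinylcyclobutenone 7. A second 4π opening of 7 gives dienylketene 8, and 6π electrocyclisation between the ketene carbon and the methylene terminus closes the six-membered carbocycle as dienone 9, which tautomerises to phenol 10. The closest known reaction type is the Danheiser benzannulation of 3-alkylcyclobutenones with alkoxyalkynes, which gives 3-alkoxy-2,5-disubstituted phenols of this pattern. Ring closures: the transient four-membered ring by [2+2] cycloaddition, the benzene ring by thermally allowed disrotatory 6π electrocyclisation onto an unsubstituted CH2 terminus. No stereocentre survives, because the single sp3 centre of 7 is destroyed on ring opening. The step needs regiocontrol in the [2+2], secured by the polarisation of the ynol ether (oxygen-bearing carbon to the ketene alpha-carbon), chemoselection of 5 over ketene dimerisation, secured by excess 5 and the low stationary concentration of 6, and a dienylketene with the vinyl group cis to the ketene, which should be reached because the ring opening of 7 is reversible.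

Step 4
Reactants: 10 3-ethoxy-2-methyl-5-(2-phenylethyl)phenol
Product: 12 2-hydroxy-3-methyl-6-(2-phenylethyl)cyclohexa-2,5-diene-1,4-dione, via ethoxy-ortho-quinone 11 (not isolated)
Conditions: IBX (1.2 equiv), DMF, rt; then 2 M aq. H2SO4, THF, rt
Reagents that add atoms: IBX (2-iodoxybenzoic acid), O=C1OI(=O)(O)c2ccccc12; water, O
Why: Phenol 10 should ligate IBX and the aryloxy-λ5-iodane should deliver oxygen to the only free ortho carbon (the other ortho position carries the methyl group) while pentavalent iodine falls to monovalent iodine (IBX oxidation of an electron-rich phenol to an ortho-quinone), after which the ethoxy group of ortho-quinone 11, a vinylogous ester, is hydrolysed by addition–elimination of water to the stable 2-hydroxy-1,4-quinone tautomer 12; no stereocentre is formed.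

Step 5
Reactants: 12 2-hydroxy-3-methyl-6-(2-phenylethyl)cyclohexa-2,5-diene-1,4-dione (two molecules)
Product: 15 4,4'-dihydroxy-5,5'-dimethyl-2,2'-bis(2-phenylethyl)-[1,1'-bi(cyclohexa-1,4-dien-1-yl)]-3,3',6,6'-tetrone (the target), via triol 13 (not isolated), via hexol 14 (not isolated)
Conditions: Zn dust (0.5 equiv), AcOH, Ar, rt; then CF3CO2H (cat.), 40 °C; then Ag2O (1.1 equiv), rt
Reagents that add atoms: none
Why: Zinc in acetic acid should reduce half of 12 to triol 13, whose only unsubstituted ring carbon (ortho and para to hydroxyl groups) adds in a Friedel–Crafts-type conjugate addition to the only unsubstituted, acid-activated ring carbon of the remaining 12 (quinone–hydroquinone coupling, the reaction type behind the autoxidative dimerisation of benzene-1,2,4-triol), and Ag2O then oxidises hexol 14 to the bis-quinone; the new axis carries no stereodescriptor in the target.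

**Compound list**

1 | 4-phenylbut-1-yne | C#CCCc1ccccc1 | starting material
2 | trichloroacetyl chloride | ClC(Cl)(Cl)C(Cl)=O | starting material
3 | 4,4-dichloro-3-(2-phenylethyl)cyclobut-2-en-1-one | O=C1C=C(CCc2ccccc2)C1(Cl)Cl | intermediate
4 | 3-(2-phenylethyl)cyclobut-2-en-1-one | O=C1C=C(CCc2ccccc2)C1 | intermediate
5 | 1-ethoxyprop-1-yne | CCOC#CC | starting material
6 | 3-methylidene-5-phenylpent-1-en-1-one (vinylketene) | O=C=CC(=C)CCc1ccccc1 | intermediate (not isolated)
7 | 3-ethoxy-2-methyl-4-(4-phenylbut-1-en-2-yl)cyclobut-2-en-1-one (racemic, transient) | CCOC1=C(C)C(=O)C1C(=C)CCc1ccccc1 | intermediate (not isolated)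
8 | (3E)-3-ethoxy-2-methyl-5-methylidene-7-phenylhepta-1,3-dien-1-one (dienylketene) | O=C=C(C)/C(OCC)=C\C(=C)CCc1ccccc1 | intermediate (not isolated)
9 | 3-ethoxy-2-methyl-5-(2-phenylethyl)cyclohexa-2,4-dien-1-one | CCOC1=C(C)C(=O)CC(CCc2ccccc2)=C1 | intermediate (not isolated)
10 | 3-ethoxy-2-methyl-5-(2-phenylethyl)phenol | CCOc1cc(CCc2ccccc2)cc(O)c1C | intermediate
11 | 4-ethoxy-3-methyl-6-(2-phenylethyl)cyclohexa-3,5-diene-1,2-dione | CCOC1=C(C)C(=O)C(=O)C(CCc2ccccc2)=C1 | intermediate (not isolated)
12 | 2-hydroxy-3-methyl-6-(2-phenylethyl)cyclohexa-2,5-diene-1,4-dione | CC1=C(O)C(=O)C(CCc2ccccc2)=CC1=O | intermediate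
13 | 3-methyl-6-(2-phenylethyl)benzene-1,2,4-triol | Cc1c(O)cc(CCc2ccccc2)c(O)c1O | intermediate (not isolated)
14 | 3,3'-dimethyl-6,6'-bis(2-phenylethyl)-[1,1'-biphenyl]-2,2',4,4',5,5'-hexol | Cc1c(O)c(-c2c(O)c(C)c(O)c(O)c2CCc3ccccc3)c(CCc4ccccc4)c(O)c1O | intermediate (not isolated)
15 | 4,4'-dihydroxy-5,5'-dimethyl-2,2'-bis(2-phenylethyl)-[1,1'-bi(cyclohexa-1,4-dien-1-yl)]-3,3',6,6'-tetrone | CC1=C(O)C(=O)C(CCc2ccccc2)=C(C2=C(CCc3ccccc3)C(=O)C(O)=C(C)C2=O)C1=O | target

**Step count and risks**

Total step count: 5. Longest linear sequence: 5 steps (1 to 3 to 4 to 10 to 12 to 15).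

Steps most likely to fail:

Step 5. The conjugate addition has to occur at a ring carbon flanked by the phenethyl group and a carbonyl, so it may be slow. Degenerate redox exchange between 12 and 13, O-arylation, or acid-induced cyclodehydration of the 2,2'-dihydroxybiaryl to a dibenzofuran could then take over. The fallback makes the inter-ring bond by a classical Ullmann biaryl synthesis before any quinone is present; it sets out from 10 and comes back at 15. Ethylation of 10 (EtI, K2CO3, DMF) should give the symmetrical diether 1,3-diethoxy-2-methyl-5-(2-phenylethyl)benzene F1. Iodination (N-iodosuccinimide, cat. CF3CO2H, MeCN) at one of its two equivalent ring CH positions should give 1,3-diethoxy-4-iodo-2-methyl-5-(2-phenylethyl)benzene F2. Ullmann coupling (activated Cu powder, DMF, 150 °C) should give 2,2',4,4'-tetraethoxy-3,3'-dimethyl-6,6'-bis(2-phenylethyl)-1,1'-biphenyl F3. BBr3 (CH2Cl2, −78 °C to rt) should cleave the four ethers to 3,3'-dimethyl-6,6'-bis(2-phenylethyl)-[1,1'-biphenyl]-2,2',4,4'-tetrol F4. IBX (2.4 equiv, DMF) should then oxygenate each resorcinol ring at its only free position to give 15.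

Step 4. Water may add in conjugate fashion to the free ring position of ortho-quinone 11 instead of displacing the ethoxy group, or 11 may decompose or be over-oxidised before hydrolysis. The fallback replaces ortho oxygen transfer by a Teuber radical oxidation at the free para position; it sets out from 10 and comes back at 12. Potassium nitrosodisulfonate ON(SO3K)2 (KH2PO4 buffer, acetone/H2O) should give 3-ethoxy-2-methyl-5-(2-phenylethyl)cyclohexa-2,5-diene-1,4-dione F5. Hydrolysis of this ethoxyquinone (aq. NaOH, MeOH, then dilute HCl) should give the hydroxyquinone, which is the same compound as 12.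

Step 1. Dichloroketene may oligomerise faster than it adds to the unactivated alkyne, and 3 may rearrange by a 1,3-chlorine shift to its 2,4-dichloro isomer before it is reduced. The fallback is a keteniminium–alkyne [2+2] cycloaddition (Ghosez type) that needs no dechlorination; it sets out from 1 and comes back at 4. N,N-Dimethylacetamide, Tf2O and 2,4,6-collidine (ClCH2CH2Cl, reflux) with 1 should give N,N-dimethyl-3-(2-phenylethyl)cyclobut-2-en-1-iminium trifluoromethanesulfonate F6. Hydrolysis (aq. NaHCO3) should give 4 directly.

Further compounds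
F1 | step 5 | 1,3-diethoxy-2-methyl-5-(2-phenylethyl)benzene | CCOc1cc(CCc2ccccc2)cc(OCC)c1C
F2 | step 5 | 1,3-diethoxy-4-iodo-2-methyl-5-(2-phenylethyl)benzene | CCOc1cc(CCc2ccccc2)c(I)c(OCC)c1C
F3 | step 5 | 2,2',4,4'-tetraethoxy-3,3'-dimethyl-6,6'-bis(2-phenylethyl)-1,1'-biphenyl | CCOc1cc(CCc2ccccc2)c(-c2c(CCc3ccccc3)cc(OCC)c(C)c2OCC)c(OCC)c1C
F4 | step 5 | 3,3'-dimethyl-6,6'-bis(2-phenylethyl)-[1,1'-biphenyl]-2,2',4,4'-tetrol | Cc1c(O)cc(CCc2ccccc2)c(-c2c(CCc3ccccc3)cc(O)c(C)c2O)c1O
F5 | step 4 | 3-ethoxy-2-methyl-5-(2-phenylethyl)cyclohexa-2,5-diene-1,4-dione | CCOC1=C(C)C(=O)C=C(CCc2ccccc2)C1=O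
F6 | step 1 | N,N-dimethyl-3-(2-phenylethyl)cyclobut-2-en-1-iminium trifluoromethanesulfonate | C[N+](C)=C1C=C(CCc2ccccc2)C1.[O-]S(=O)(=O)C(F)(F)F
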